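**Retrosynthetic overview**
- Feature: the acyclic C1–C7 chain has oxygen-bearing stereocentres at C3 and C5 (both S) on either side of the C4 methylene. In the parent 3,5-diol a twofold axis through C4 exchanges the two carbinols and their identical CH2CH2–(4-hydroxy-3-methoxyphenyl) arms, so the hydroxyls are homotopic and placing one acetyl group involves no regiochemical choice.
- Disconnection 1: the O-acetyl group and the two phenol O–H bonds (carried as benzyl ethers) lead back to the C2-symmetric (3S,5S)-diol bis(benzyl ether).
- Disconnection 2: C1–C2 and C6–C7 together lead back to two equivalents of a 4-(benzyloxy)-3-methoxybenzyl Grignard reagent and (2R,4R)-1,2:4,5-diepoxypentane, which holds C2–C6 and both stereocentres.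
- Precursors: the diepoxide comes from 1,5-dichloropentane-2,4-dione (asymmetric hydrogenation, base closure); the Grignard reagent from 4-(benzyloxy)-3-methoxybenzyl alcohol (chlorination, magnesium insertion).
- Rings: both benzene rings are bought. Only auxiliary rings are made: two oxiranes (step 4, opened in step 5), then a 1,3-dioxane orthoester (step 6, opened in the same flask).

Key step: step 5

Assumption: (S)-BINAP is taken as the ligand enantiomer that gives the (2R,4R)-dichlorodiol, by analogy with the sense known for 4-chloro-3-oxobutanoates (CH2Cl outranks the chain carbon); this is to be checked on the crystalline dichlorodiol before it is carried on, and (R)-BINAP is used if the sense proves reversed. Both starting materials are taken as catalogue compounds.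

**Route**

Step 1
Reactants: 1 4-(benzyloxy)-3-methoxybenzyl alcohol
Product: 3 4-(benzyloxy)-3-methoxybenzyl chloride, via chlorosulfite ester 2 (not isolated)
Conditions: SOCl2 (1.2 equiv), CH2Cl2, 0 °C → rt; evaporation, recrystallisation
Reagents that add atoms: thionyl chloride, O=S(Cl)Cl
Why: Chlorodehydroxylation with thionyl chloride, in which the alkyl chlorosulfite collapses easily at this electron-rich benzylic carbon with loss of SO2, while the aryl benzyl ether should tolerate the brief exposure to HCl at or below room temperature.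

Step 2
Reactants: 3 4-(benzyloxy)-3-methoxybenzyl chloride
Product: 4 [4-(benzyloxy)-3-methoxybenzyl]magnesium chloride (titrated solution, used directly)
Conditions: Mg turnings (3 equiv, activated with a crystal of I2), 2-MeTHF, 0–10 °C, slow addition of dilute 3
Reagents that add atoms: magnesium, [Mg]
Why: Grignard formation by insertion of magnesium into the benzylic C–Cl bond, where the chloride (not bromide), excess metal, low temperature, 2-MeTHF and slow addition keep the halide concentration low and should hold back Wurtz homocoupling.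

Step 3
Reactants: 5 1,5-dichloropentane-2,4-dione
Product: 7 (2R,4R)-1,5-dichloropentane-2,4-diol, via (4R)-hydroxy ketone 6 (not isolated)
Conditions: H2 (about 80 bar), [RuCl2((S)-BINAP)]2·NEt3 (0.2 mol%), MeOH, 25–50 °C; recrystallisation
Reagents that add atoms: none
Why: Noyori Ru–BINAP hydrogenation of a 1,3-diketone through its chelated β-dicarbonyl form, in which catalyst control sets C4 of hydroxy ketone 6 and then, reinforced by the β-hydroxyl, C2, so the anti (C2-symmetric) diol should predominate and crystallisation should remove the minor meso isomer and raise the ee.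

Step 4
Reactants: 7 (2R,4R)-1,5-dichloropentane-2,4-diol
Product: 9 (2R,4R)-1,2:4,5-diepoxypentane, via epoxy chlorohydrin 8 (not isolated)
Conditions: powdered KOH (4 equiv), Et2O, rt; filtration, careful fractional distillation
Reagents that add atoms: none
Why: Two intramolecular Williamson etherifications (3-exo-tet), in which each alkoxide displaces the chloride of its own CH2Cl group, so the bonds at C2 and C4 are not touched and the (R,R) configuration is retained.

Step 5
Reactants: 9 (2R,4R)-1,2:4,5-diepoxypentane; 4 [4-(benzyloxy)-3-methoxybenzyl]magnesium chloride (3 equiv used, 2 consumed)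
Product: 12 (3S,5S)-1,7-bis[4-(benzyloxy)-3-methoxyphenyl]heptane-3,5-diol, via epoxy alkoxide 10 (not isolated), via bis-alkoxide 11 (not isolated)
Conditions: CuI (20 mol% relative to 9), 2-MeTHF/THF, 9 added to the reagent at −40 °C, then → −10 °C; sat. aq NH4Cl
Reagents that add atoms: none
Why: Copper(I)-catalysed Grignard opening of terminal epoxides: the benzylmagnesium chloride transmetalates to a benzylcuprate that attacks each oxirane at its unsubstituted CH2 carbon in an SN2 manner, and reductive elimination from copper gives the C1–C2 and C6–C7 bonds and a magnesium alkoxide. The closest precedent is the two-directional opening of C2-symmetric terminal bis-epoxides by cuprates and copper-catalysed Grignard reagents. No ring is closed; the two oxiranes are opened. No stereocentre is created: the stereogenic C–O bonds stay intact, so the (2R,4R) centres of 9 are carried over unchanged and become (3S,5S) in 12 only because the CIP ranking of the flanking carbons switches. The step needs attack at the terminal carbon, reaction through the benzylic carbon and not the ring ortho position, and no chloride opening by magnesium salts; the monosubstituted oxiranes, the soft copper nucleophile, low temperature and an excess of reagent over 9 throughout should secure these. Because the two oxiranes are homotopic, the first opening gives one epoxy alkoxide 10 and the second one bis-alkoxide 11, so no mixture of constitutional isomers can arise.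

Step 6
Reactants: 12 (3S,5S)-1,7-bis[4-(benzyloxy)-3-methoxyphenyl]heptane-3,5-diol
Product: 14 (3S,5S)-1,7-bis[4-(benzyloxy)-3-methoxyphenyl]-5-hydroxyheptan-3-yl acetate, via cyclic orthoacetate 13 (not isolated)
Conditions: MeC(OMe)3 (1.5 equiv), PPTS (5 mol%), CH2Cl2, rt; then H2O/THF, rt; NaHCO3 work-up
Reagents that add atoms: trimethyl orthoacetate, COC(C)(OC)OC; water, O
Why: Acid-catalysed orthoester exchange gives the 2-methoxy-2-methyl-1,3-dioxane, whose hydrolysis passes through the 1,3-dioxan-2-ylium ion and can open only to a hydroxy acetate, so exactly one acetyl group is delivered, and since the two hydroxyls are homotopic either opening (and any later 1,3-acyl shift) gives the same (3S,5S)-monoacetate.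

Step 7
Reactants: 14 (3S,5S)-1,7-bis[4-(benzyloxy)-3-methoxyphenyl]-5-hydroxyheptan-3-yl acetate
Product: 17 (3S,5S)-5-hydroxy-1,7-bis(4-hydroxy-3-methoxyphenyl)heptan-3-yl acetate (target), via 1-aryl monobenzyl ether 15 (not isolated), via 7-aryl monobenzyl ether 16 (not isolated)
Conditions: H2 (1 atm), 10% Pd/C, EtOAc, rt
Reagents that add atoms: none
Why: Palladium-catalysed hydrogenolysis cleaves only the two ArO–CH2Ph bonds, whereas the secondary acetate, the non-benzylic secondary alcohol and the methyl ethers are inert under neutral conditions and the stereocentres are not involved.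

**Compound list**
1 | 4-(benzyloxy)-3-methoxybenzyl alcohol | COc1cc(CO)ccc1OCc1ccccc1 | starting material
2 | [4-(benzyloxy)-3-methoxyphenyl]methyl chlorosulfite | COc1cc(COS(=O)Cl)ccc1OCc1ccccc1 | intermediate (not isolated)
3 | 4-(benzyloxy)-3-methoxybenzyl chloride | COc1cc(CCl)ccc1OCc1ccccc1 | intermediate
4 | [4-(benzyloxy)-3-methoxybenzyl]magnesium chloride | COc1cc(C[Mg]Cl)ccc1OCc1ccccc1 | intermediate
5 | 1,5-dichloropentane-2,4-dione | ClCC(=O)CC(=O)CCl | starting material
6 | (4R)-1,5-dichloro-4-hydroxypentan-2-one | ClCC(=O)C[C@@H](O)CCl | intermediate (not isolated)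
7 | (2R,4R)-1,5-dichloropentane-2,4-diol | ClC[C@H](O)C[C@@H](O)CCl | intermediate
8 | (2R)-1-chloro-3-[(2R)-oxiran-2-yl]propan-2-ol | ClC[C@H](O)C[C@@H]1CO1 | intermediate (not isolated)
9 | (2R,4R)-1,2:4,5-diepoxypentane | C1O[C@@H]1C[C@@H]1CO1 | intermediate
10 | chloromagnesium (2S)-4-[4-(benzyloxy)-3-methoxyphenyl]-1-[(2R)-oxiran-2-yl]butan-2-olate | COc1cc(CC[C@H](O[Mg]Cl)C[C@@H]2CO2)ccc1OCc1ccccc1 | intermediate (not isolated)
11 | bis(chloromagnesium) (3S,5S)-1,7-bis[4-(benzyloxy)-3-methoxyphenyl]heptane-3,5-diolate | COc1cc(CC[C@H](O[Mg]Cl)C[C@@H](O[Mg]Cl)CCc2ccc(OCc3ccccc3)c(OC)c2)ccc1OCc1ccccc1 | intermediate (not isolated)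
12 | (3S,5S)-1,7-bis[4-(benzyloxy)-3-methoxyphenyl]heptane-3,5-diol | COc1cc(CC[C@H](O)C[C@@H](O)CCc2ccc(OCc3ccccc3)c(OC)c2)ccc1OCc1ccccc1 | intermediate
13 | (4S,6S)-4,6-bis{2-[4-(benzyloxy)-3-methoxyphenyl]ethyl}-2-methoxy-2-methyl-1,3-dioxane | COc1cc(CC[C@H]2C[C@H](CCc3ccc(OCc4ccccc4)c(OC)c3)OC(C)(OC)O2)ccc1OCc1ccccc1 | intermediate (not isolated)
14 | (3S,5S)-1,7-bis[4-(benzyloxy)-3-methoxyphenyl]-5-hydroxyheptan-3-yl acetate | COc1cc(CC[C@H](O)C[C@H](CCc2ccc(OCc3ccccc3)c(OC)c2)OC(C)=O)ccc1OCc1ccccc1 | intermediate
15 | (3S,5S)-1-[4-(benzyloxy)-3-methoxyphenyl]-5-hydroxy-7-(4-hydroxy-3-methoxyphenyl)heptan-3-yl acetate | COc1cc(CC[C@H](O)C[C@H](CCc2ccc(OCc3ccccc3)c(OC)c2)OC(C)=O)ccc1O | intermediate (not isolated)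
16 | (3S,5S)-7-[4-(benzyloxy)-3-methoxyphenyl]-5-hydroxy-1-(4-hydroxy-3-methoxyphenyl)heptan-3-yl acetate | COc1cc(CC[C@H](O)C[C@H](CCc2ccc(O)c(OC)c2)OC(C)=O)ccc1OCc1ccccc1 | intermediate (not isolated)
17 | (3S,5S)-5-hydroxy-1,7-bis(4-hydroxy-3-methoxyphenyl)heptan-3-yl acetate | COc1cc(CC[C@H](O)C[C@H](CCc2ccc(O)c(OC)c2)OC(C)=O)ccc1O | target

**Step count**
Total steps: 7. Longest linear sequence: 5 steps (5 → 7 → 9 → 12 → 14 → 17, or equally 1 → 3 → 4 → 12 → 14 → 17).

**Steps most likely to fail**

Step 5. The oxiranes may be opened by chloride under the influence of magnesium salts, the reaction may stall after the first opening, or the benzyl reagent may be lost to homocoupling or react through its ring ortho position. The fallback keeps the same two bonds but uses a stabilised benzyl anion; it sets out from 3 and 9 and comes back at 12. Chloride 3 is treated with sodium benzenesulfinate (DMF, rt) to give 4-(benzyloxy)-3-methoxybenzyl phenyl sulfone F1. Deprotonation (n-BuLi, THF, −78 °C) gives the α-lithio sulfone F2. About 2.3 equiv of F2 with BF3·OEt2 at −78 °C should open 9 at both CH2 termini to give the bis-sulfonyl diol F3, as a mixture of epimers at the two sulfonyl carbons. Reductive desulfonylation (6% Na/Hg, Na2HPO4, MeOH–THF, −20 °C) removes both sulfonyl groups and with them the extra stereocentres, returning to 12.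

Step 2. Wurtz homocoupling during magnesium insertion may consume the electron-rich benzyl chloride, or initiation may be erratic. The fallback never has a benzyl halide and a benzyl–metal species in the same flask; it sets out from 3 and comes back at 4. Chloride 3 is substituted with Bu3SnLi (from Bu3SnH and LDA, THF, −78 °C) to give tributyl{[4-(benzyloxy)-3-methoxyphenyl]methyl}stannane F4. Tin–lithium exchange (n-BuLi, THF, −78 °C) gives [4-(benzyloxy)-3-methoxybenzyl]lithium F5. Transmetalation with anhydrous MgCl2 in THF gives 4, which enters step 5 unchanged.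

Step 6. Closure to the six-membered cyclic orthoester may be incomplete, because the anti-diol forces one arm axial; acyclic mixed orthoesters would then hydrolyse to mixtures of diol, mono- and diacetate. The fallback sets out from 12 and comes back at 14. Exhaustive acetylation (Ac2O, pyridine, DMAP, CH2Cl2) gives (3S,5S)-1,7-bis[4-(benzyloxy)-3-methoxyphenyl]heptane-3,5-diyl diacetate F6. Controlled methanolysis (K2CO3, 0.3 equiv, MeOH–THF, 0 °C, stopped near half conversion) removes one of the two homotopic acetates to give 14. Recovered F6 and 12 are recycled.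

Further compounds
F1 | step 5 | 4-(benzyloxy)-3-methoxybenzyl phenyl sulfone | COc1cc(CS(=O)(=O)c2ccccc2)ccc1OCc1ccccc1
F2 | step 5 | {[4-(benzyloxy)-3-methoxyphenyl](phenylsulfonyl)methyl}lithium | COc1cc(C([Li])S(=O)(=O)c2ccccc2)ccc1OCc1ccccc1
F3 | step 5 | (3R,5R)-1,7-bis[4-(benzyloxy)-3-methoxyphenyl]-1,7-bis(phenylsulfonyl)heptane-3,5-diol (C1/C7 epimer mixture; same spatial arrangement at the carbinols as 12, descriptor change formal) | COc1cc(C(C[C@H](O)C[C@@H](O)CC(c2ccc(OCc3ccccc3)c(OC)c2)S(=O)(=O)c2ccccc2)S(=O)(=O)c2ccccc2)ccc1OCc1ccccc1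
F4 | step 2 | tributyl{[4-(benzyloxy)-3-methoxyphenyl]methyl}stannane | CCCC[Sn](CCCC)(CCCC)Cc1ccc(OCc2ccccc2)c(OC)c1
F5 | step 2 | [4-(benzyloxy)-3-methoxybenzyl]lithium | COc1cc(C[Li])ccc1OCc1ccccc1
F6 | step 6 | (3S,5S)-1,7-bis[4-(benzyloxy)-3-methoxyphenyl]heptane-3,5-diyl diacetate | COc1cc(CC[C@H](OC(C)=O)C[C@H](CCc2ccc(OCc3ccccc3)c(OC)c2)OC(C)=O)ccc1OCc1ccccc1
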